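**Plan**

1. Retrosynthetic cuts (spiro[4.5]decane locants: C1 O-isobutyryl, C3 isopropenyl, C4 ring CH2, C5 spiro atom, C6=C7–C8=O enone, C9 OAc, C10 CH–CH3): C9–OAc (enone α'-acetoxylation); isopropenyl ⇒ acetyl (Wittig); then the cyclopentane bond C3–C4 by a retro-semipinacol ring enlargement to a spiro[5.5]undecene cis-diol monomesylate; that cyclohexene by ring-closing metathesis; the two arms on the quaternary carbon by enolate methallylation and aldehyde allylation; ring A by Michael/aldol.
2. Enabling feature: the exocyclic isopropenyl carbon on C3 stands one bond from the ring CH2 C4 that hangs on spiro C5. A latent acetyl carbon next to a ring CH is the retron of a six-to-five ring contraction in which C4 shifts from a ring C(OH)CH3 carbon to the neighbouring ring CH–OMs carbon.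
3. Forward ring order: cyclohexenone ring A first; a six-membered ring B is then closed on the quaternary carbon by metathesis and contracted to the cyclopentane in the key step; isopropenyl and the C9 acetate come last.
4. Stereochemistry: C10 from the prolinol-ether-catalysed Michael addition; C5 by alkylation anti to the C10 methyl; C1 by reagent-controlled allylboration; C3 by face-selective dihydroxylation, relayed with inversion through the 1,2-shift; C9 by acetoxylation anti to the C10 methyl.

Key step: step 11

Remark: the tertiary carbinol carbon of 6, 7 and 8 is formed without control and is erased in step 5; C1 of 4 equilibrates through the enol until step 2 fixes it.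

**Step 1**
Reactants: 1 methyl 3-oxobutanoate (methyl acetoacetate); 2 (E)-but-2-enal (crotonaldehyde)
Product: 4 methyl (6R)-6-methyl-2-oxocyclohex-3-ene-1-carboxylate (C1 epimers), via Michael adduct 3 (not isolated)
Conditions: (S)-α,α-diphenylprolinol trimethylsilyl ether (10 mol%), PhCO2H (10 mol%), toluene, 0 °C → rt; then p-TsOH·H2O (20 mol%), 80 °C
Reagents that add atoms: none
Why: Iminium-activated asymmetric Michael addition of the β-keto ester to the enal (diarylprolinol silyl ether catalysis) should set the methyl-bearing centre (future C10) as (R) by attack anti to the diphenyl(silyloxy)methyl group of the (E)-iminium ion; acid then closes ring A by intramolecular aldol condensation of the acetyl methyl on the aldehyde.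

**Step 2**
Reactants: 4 methyl (6R)-6-methyl-2-oxocyclohex-3-ene-1-carboxylate
Product: 5 methyl (1R,6R)-6-methyl-1-(2-methylprop-2-en-1-yl)-2-oxocyclohex-3-ene-1-carboxylate
Conditions: K2CO3, 3-bromo-2-methylprop-1-ene, acetone, reflux
Reagents that add atoms: 3-bromo-2-methylprop-1-ene (methallyl bromide), C=C(C)CBr
Why: C-alkylation of the β-keto ester enolate with a soft allylic bromide; the electrophile should enter anti to the adjacent pseudoaxial methyl, so the quaternary carbon (future spiro C5) carries the ester cis and the methallyl group trans to that methyl.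

**Step 3**
Reactants: 5 methyl (1R,6R)-6-methyl-1-(2-methylprop-2-en-1-yl)-2-oxocyclohex-3-ene-1-carboxylate
Product: 6 methyl (1R,6R)-2-hydroxy-2,6-dimethyl-1-(2-methylprop-2-en-1-yl)cyclohex-3-ene-1-carboxylate (C2 epimers)
Conditions: MeLi (1.1 equiv), THF, −78 °C; H2O quench at −78 °C
Reagents that add atoms: methyllithium, [Li]C
Why: 1,2-Addition of methyllithium to the enone carbonyl, which has no α-hydrogen and is far more electrophilic than the hindered ester at −78 °C; the carbinol configuration is immaterial because this carbon becomes sp2 in step 5.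

**Step 4**
Reactants: 6 methyl (1R,6R)-2-hydroxy-2,6-dimethyl-1-(2-methylprop-2-en-1-yl)cyclohex-3-ene-1-carboxylate
Product: 7 (5R,6S)-6-(hydroxymethyl)-1,5-dimethyl-6-(2-methylprop-2-en-1-yl)cyclohex-2-en-1-ol (C1 epimers)
Conditions: LiAlH4, THF, 0 °C → rt
Reagents that add atoms: none
Why: Hydride reduction of the neopentyl-type methyl ester to the primary alcohol; no stereocentre is touched.

**Step 5**
Reactants: 7 (5R,6S)-6-(hydroxymethyl)-1,5-dimethyl-6-(2-methylprop-2-en-1-yl)cyclohex-2-en-1-ol
Product: 9 (1R,6R)-2,6-dimethyl-1-(2-methylprop-2-en-1-yl)-4-oxocyclohex-2-ene-1-carbaldehyde, via hydroxy aldehyde 8 (not isolated)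
Conditions: pyridinium chlorochromate [C5H5NH][CrO3Cl] (4 equiv), Celite, CH2Cl2, rt
Reagents that add atoms: none
Why: The chromium reagent oxidises the primary alcohol to the non-enolisable aldehyde and effects the Babler–Dauben oxidative 1,3-transposition of the tertiary allylic alcohol, which should give the 3-methyl enone of ring A.

**Step 6**
Reactants: 9 (1R,6R)-2,6-dimethyl-1-(2-methylprop-2-en-1-yl)-4-oxocyclohex-2-ene-1-carbaldehyde
Product: 11 (4R,5R)-4-[(1R)-1-hydroxybut-3-en-1-yl]-3,5-dimethyl-4-(2-methylprop-2-en-1-yl)cyclohex-2-en-1-one, via borinate ester 10 (not isolated)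
Conditions: (+)-Ipc2B(allyl) [(−)-α-pinene series] (1.2 equiv), Et2O/pentane, −100 → −78 °C; then HOCH2CH2NH2, rt
Reagents that add atoms: (+)-B-allyldiisopinocampheylborane, C=CCB([C@H]1C[C@H]2C[C@@H]([C@@H]1C)C2(C)C)[C@H]1C[C@H]2C[C@@H]([C@@H]1C)C2(C)C
Why: Brown asymmetric allylboration through a chair six-membered transition state; the (+)-reagent should add allyl to the Re face of the aldehyde and set the (R)-carbinol (future C1) under reagent control, while the aldehyde reacts much faster than the hindered conjugated ketone.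

**Step 7**
Reactants: 11 (4R,5R)-4-[(1R)-1-hydroxybut-3-en-1-yl]-3,5-dimethyl-4-(2-methylprop-2-en-1-yl)cyclohex-2-en-1-one
Product: 12 (1R)-1-[(1R,6R)-2,6-dimethyl-1-(2-methylprop-2-en-1-yl)-4-oxocyclohex-2-en-1-yl]but-3-en-1-yl 2-methylpropanoate
Conditions: i-PrCOCl, pyridine, DMAP (cat.), CH2Cl2, 0 °C → rt
Reagents that add atoms: 2-methylpropanoyl chloride (isobutyryl chloride), CC(C)C(Cl)=O
Why: DMAP-catalysed acylation installs the C1 ester of the target early, so that the hydroxyl cannot direct the osmylation of step 9 to its own face.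

**Step 8**
Reactants: 12 (1R)-1-[(1R,6R)-2,6-dimethyl-1-(2-methylprop-2-en-1-yl)-4-oxocyclohex-2-en-1-yl]but-3-en-1-yl 2-methylpropanoate
Product: 13 (1R,6R,11R)-4,7,11-trimethyl-9-oxospiro[5.5]undeca-3,7-dien-1-yl 2-methylpropanoate
Conditions: second-generation Grubbs catalyst RuCl2(=CHPh)(H2IMes)(PCy3) (5 mol%), CH2Cl2, 40 °C
Reagents that add atoms: none
Why: Ring-closing metathesis of the allyl and methallyl arms on the quaternary carbon closes six-membered ring B with a trisubstituted alkene; the conjugated, hindered enone alkene does not take part.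

**Step 9**
Reactants: 13 (1R,6R,11R)-4,7,11-trimethyl-9-oxospiro[5.5]undeca-3,7-dien-1-yl 2-methylpropanoate
Product: 14 (1R,3R,4S,6R,11R)-3,4-dihydroxy-4,7,11-trimethyl-9-oxospiro[5.5]undec-7-en-1-yl 2-methylpropanoate
Conditions: OsO4 (2 mol%), N-methylmorpholine N-oxide, acetone/H2O, 0 °C → rt
Reagents that add atoms: osmium tetroxide (catalytic oxygen carrier), O=[Os](=O)(=O)=O; N-methylmorpholine N-oxide, C[N+]1([O-])CCOCC1; water, O
Why: Upjohn cis-dihydroxylation of the electron-rich trisubstituted alkene; in the ring B half-chair with the C1 ester pseudoequatorial, C11 of ring A is pseudoaxial on the ester face, so the reagent should add to the opposite face and place both hydroxyls trans to the ester.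

**Step 10**
Reactants: 14 (1R,3R,4S,6R,11R)-3,4-dihydroxy-4,7,11-trimethyl-9-oxospiro[5.5]undec-7-en-1-yl 2-methylpropanoate
Product: 15 (1R,3R,4S,6R,11R)-4-hydroxy-3-(methanesulfonyloxy)-4,7,11-trimethyl-9-oxospiro[5.5]undec-7-en-1-yl 2-methylpropanoate
Conditions: MsCl (1.1 equiv), Et3N, CH2Cl2, −20 °C
Reagents that add atoms: methanesulfonyl chloride, CS(Cl)(=O)=O
Why: Sulfonylation of the secondary hydroxyl is much faster than that of the tertiary one, which leaves the tertiary carbinol free as the migration origin.

**Step 11**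
Reactants: 15 (1R,3R,4S,6R,11R)-4-hydroxy-3-(methanesulfonyloxy)-4,7,11-trimethyl-9-oxospiro[5.5]undec-7-en-1-yl 2-methylpropanoate
Product: 17 (1R,3S,5R,10R)-3-acetyl-6,10-dimethyl-8-oxospiro[4.5]dec-6-en-1-yl 2-methylpropanoate, via aluminium alkoxide 16 (not isolated)
Conditions: Et3Al (3 equiv), CH2Cl2, −78 → 0 °C
Reagents that add atoms: none
Why: Et3Al converts the tertiary hydroxyl into a diethylaluminium alkoxide and, as a Lewis acid, loosens the secondary mesylate; the ring bond C4–C5 lying antiperiplanar to the equatorial C3–OMs bond then migrates, so the ring CH2 (C5 of 15, C4 of 17) leaves the carbinol carbon, bonds to C3, and the carbinol carbon becomes the acetyl carbonyl. The closest known reaction type is the organoaluminium-promoted semipinacol (Tsuchihashi–Suzuki) rearrangement of 2-sulfonyloxy alcohols, the sulfonate counterpart of the Tiffeneau–Demjanov ring contraction. The cyclopentane closes by a 1,2-alkyl shift, an intramolecular displacement through a three-centre transition state (3-exo-tet in form) that contracts ring B from six to five members. The only new stereocentre, C3 of 17, arises by inversion at the mesylate carbon, so its (S) configuration follows from the (3R) carbinol set in step 9. The step needs ring-bond migration in preference to methyl shift, epoxide closure or elimination: the cis OH/OMs relationship excludes epoxide formation, and the chair with equatorial mesylate should be favoured because the other chair (methyl anti to an axial mesylate) suffers a syn-diaxial clash between the C4 methyl and C11 of ring A.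

**Step 12**
Reactants: 17 (1R,3S,5R,10R)-3-acetyl-6,10-dimethyl-8-oxospiro[4.5]dec-6-en-1-yl 2-methylpropanoate
Product: 18 (1R,3S,5R,10R)-6,10-dimethyl-8-oxo-3-(prop-1-en-2-yl)spiro[4.5]dec-6-en-1-yl 2-methylpropanoate
Conditions: Ph3PCH3Br, KOC(CH3)3 (1.2 equiv ylide), THF, −78 → 0 °C
Reagents that add atoms: methylidenetriphenylphosphorane (from methyltriphenylphosphonium bromide), C=P(c1ccccc1)(c1ccccc1)c1ccccc1
Why: Wittig methylenation should take the saturated methyl ketone in preference to the less electrophilic β,β-disubstituted enone carbonyl (the selectivity known for the Wieland–Miescher ketone), and the low temperature limits epimerisation at C3.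

**Step 13**
Reactants: 18 (1R,3S,5R,10R)-6,10-dimethyl-8-oxo-3-(prop-1-en-2-yl)spiro[4.5]dec-6-en-1-yl 2-methylpropanoate
Product: 19 (1R,3S,5R,9R,10S)-9-(acetyloxy)-6,10-dimethyl-8-oxo-3-(prop-1-en-2-yl)spiro[4.5]dec-6-en-1-yl 2-methylpropanoate (target)
Conditions: Mn(OAc)3·2H2O (4 equiv), benzene, reflux (Dean–Stark)
Reagents that add atoms: manganese triacetate, [Mn+3].CC([O-])=O.CC([O-])=O.CC([O-])=O
Why: α'-Acetoxylation of the enone through its manganese enolate; acetate should be delivered anti to the adjacent C10 methyl to give the trans (9R) acetate, which is also the diequatorial arrangement, and an isolated isopropenyl group is expected to survive as it does in carvone.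

**Compound list**

1 | methyl 3-oxobutanoate (methyl acetoacetate) | COC(=O)CC(C)=O | starting material
2 | (E)-but-2-enal (crotonaldehyde) | C/C=C/C=O | starting material
3 | methyl (3R)-2-acetyl-3-methyl-5-oxopentanoate (Michael adduct; C2 epimers) | COC(=O)C(C(C)=O)[C@H](C)CC=O | intermediate (not isolated)
4 | methyl (6R)-6-methyl-2-oxocyclohex-3-ene-1-carboxylate (C1 epimers) | COC(=O)C1C(=O)C=CC[C@H]1C | intermediate
5 | methyl (1R,6R)-6-methyl-1-(2-methylprop-2-en-1-yl)-2-oxocyclohex-3-ene-1-carboxylate | COC(=O)[C@@]1(CC(C)=C)C(=O)C=CC[C@H]1C | intermediate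
6 | methyl (1R,6R)-2-hydroxy-2,6-dimethyl-1-(2-methylprop-2-en-1-yl)cyclohex-3-ene-1-carboxylate (C2 epimers) | COC(=O)[C@@]1(CC(C)=C)C(C)(O)C=CC[C@H]1C | intermediate
7 | (5R,6S)-6-(hydroxymethyl)-1,5-dimethyl-6-(2-methylprop-2-en-1-yl)cyclohex-2-en-1-ol (C1 epimers) | OC[C@@]1(CC(C)=C)C(C)(O)C=CC[C@H]1C | intermediate
8 | (1R,6R)-2-hydroxy-2,6-dimethyl-1-(2-methylprop-2-en-1-yl)cyclohex-3-ene-1-carbaldehyde (C2 epimers) | O=C[C@@]1(CC(C)=C)C(C)(O)C=CC[C@H]1C | intermediate (not isolated)
9 | (1R,6R)-2,6-dimethyl-1-(2-methylprop-2-en-1-yl)-4-oxocyclohex-2-ene-1-carbaldehyde | O=C[C@@]1(CC(C)=C)C(C)=CC(=O)C[C@H]1C | intermediate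
10 | O-[bis(isopinocampheyl)boryl] derivative of 11 (borinate ester, (−)-α-pinene series) | C=CC[C@@H](OB([C@H]1C[C@H]2C[C@@H]([C@@H]1C)C2(C)C)[C@H]1C[C@H]2C[C@@H]([C@@H]1C)C2(C)C)[C@@]1(CC(C)=C)C(C)=CC(=O)C[C@H]1C | intermediate (not isolated)
11 | (4R,5R)-4-[(1R)-1-hydroxybut-3-en-1-yl]-3,5-dimethyl-4-(2-methylprop-2-en-1-yl)cyclohex-2-en-1-one | C=CC[C@@H](O)[C@@]1(CC(C)=C)C(C)=CC(=O)C[C@H]1C | intermediate
12 | (1R)-1-[(1R,6R)-2,6-dimethyl-1-(2-methylprop-2-en-1-yl)-4-oxocyclohex-2-en-1-yl]but-3-en-1-yl 2-methylpropanoate | C=CC[C@@H](OC(=O)C(C)C)[C@@]1(CC(C)=C)C(C)=CC(=O)C[C@H]1C | intermediate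
13 | (1R,6R,11R)-4,7,11-trimethyl-9-oxospiro[5.5]undeca-3,7-dien-1-yl 2-methylpropanoate | CC1=CC[C@@H](OC(=O)C(C)C)[C@@]2(C1)C(C)=CC(=O)C[C@H]2C | intermediate
14 | (1R,3R,4S,6R,11R)-3,4-dihydroxy-4,7,11-trimethyl-9-oxospiro[5.5]undec-7-en-1-yl 2-methylpropanoate | C[C@@]1(O)[C@H](O)C[C@@H](OC(=O)C(C)C)[C@@]2(C1)C(C)=CC(=O)C[C@H]2C | intermediate
15 | (1R,3R,4S,6R,11R)-4-hydroxy-3-(methanesulfonyloxy)-4,7,11-trimethyl-9-oxospiro[5.5]undec-7-en-1-yl 2-methylpropanoate | C[C@@]1(O)[C@H](OS(C)(=O)=O)C[C@@H](OC(=O)C(C)C)[C@@]2(C1)C(C)=CC(=O)C[C@H]2C | intermediate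
16 | diethylaluminium alkoxide of 15 (aluminium on the C4 oxygen) | C[C@@]1(O[Al](CC)CC)[C@H](OS(C)(=O)=O)C[C@@H](OC(=O)C(C)C)[C@@]2(C1)C(C)=CC(=O)C[C@H]2C | intermediate (not isolated)
17 | (1R,3S,5R,10R)-3-acetyl-6,10-dimethyl-8-oxospiro[4.5]dec-6-en-1-yl 2-methylpropanoate | CC(=O)[C@@H]1C[C@@H](OC(=O)C(C)C)[C@@]2(C1)C(C)=CC(=O)C[C@H]2C | intermediate
18 | (1R,3S,5R,10R)-6,10-dimethyl-8-oxo-3-(prop-1-en-2-yl)spiro[4.5]dec-6-en-1-yl 2-methylpropanoate | C=C(C)[C@@H]1C[C@@H](OC(=O)C(C)C)[C@@]2(C1)C(C)=CC(=O)C[C@H]2C | intermediate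
19 | (1R,3S,5R,9R,10S)-9-(acetyloxy)-6,10-dimethyl-8-oxo-3-(prop-1-en-2-yl)spiro[4.5]dec-6-en-1-yl 2-methylpropanoate | C=C(C)[C@@H]1C[C@@H](OC(=O)C(C)C)[C@@]2(C1)C(C)=CC(=O)[C@H](OC(C)=O)[C@H]2C | target

**Step count**

Total steps: 13. Longest linear sequence: 13 steps (from 1 and 2).

**Steps most likely to fail**

Step 9. The risk is delivery of osmium tetroxide to the alkene face syn to the C1 ester, or weak discrimination between the two faces; the wrong carbinol configuration would then be carried with inversion into C3. The fallback sets out from 13 and uses the Woodward cis-hydroxylation (I2, AgOAc, wet AcOH). The iodonium ion forms on the face the electrophile prefers, acetate opens it at the tertiary carbon, and the acetoxonium ion that follows is hydrolysed on the opposite face. This should give the cis-hydroxy acetate F1, with both oxygens on the face opposite to that of first attack. K2CO3 in MeOH at 0 °C should then remove the unhindered acetate in preference to the neopentyl-type isobutyrate. The fallback returns to the route at 14.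

Step 11. The risk is methyl migration from the minor chair, elimination to an allylic alcohol, or ethyl transfer from aluminium to the new ketone in place of ring-bond migration. The fallback sets out from 13 and reaches 17 directly by oxidative ring contraction with thallium trinitrate, Tl(NO3)3·3H2O, in MeOH/CH2Cl2, followed by dilute aqueous acid. Trivalent thallium adds to the less substituted alkene carbon from the face anti to the ester while methanol adds to the tertiary carbon; loss of monovalent thallium then drives the same 1,2-shift of the ring CH2 without diol or sulfonate. The fallback returns at 17 and makes no compound outside the list (F0).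

Step 13. The risk is poor trans selectivity at C9, addition of the α'-keto radical to the isopropenyl group, or acetoxylation at the C6 methyl. The fallback sets out from 18 and uses a Rubottom sequence. LiN(SiMe3)2 and Me3SiCl in THF at −78 °C should give the cross-conjugated silyl dienol ether F2. Dimethyldioxirane in acetone at −40 °C should oxidise its electron-rich enol double bond anti to the C10 methyl and, after desilylation, give the α'-hydroxy enone F3. Ac2O, pyridine and DMAP then give 19, where the fallback returns to the route.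

**Further compounds**

F1 | step 9 | (1R,3R,4S,6R,11R)-3-(acetyloxy)-4-hydroxy-4,7,11-trimethyl-9-oxospiro[5.5]undec-7-en-1-yl 2-methylpropanoate | C[C@@]1(O)[C@H](OC(C)=O)C[C@@H](OC(=O)C(C)C)[C@@]2(C1)C(C)=CC(=O)C[C@H]2C
F0 | step 11 | none | none
F2 | step 13 | (1R,3S,5R,10R)-6,10-dimethyl-3-(prop-1-en-2-yl)-8-[(trimethylsilyl)oxy]spiro[4.5]deca-6,8-dien-1-yl 2-methylpropanoate | C=C(C)[C@@H]1C[C@@H](OC(=O)C(C)C)[C@@]2(C1)C(C)=CC(O[Si](C)(C)C)=C[C@H]2C
F3 | step 13 | (1R,3S,5R,9R,10S)-9-hydroxy-6,10-dimethyl-8-oxo-3-(prop-1-en-2-yl)spiro[4.5]dec-6-en-1-yl 2-methylpropanoate | C=C(C)[C@@H]1C[C@@H](OC(=O)C(C)C)[C@@]2(C1)C(C)=CC(=O)[C@H](O)[C@H]2C
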